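## Retrosynthetic overview

- The target (flavanone numbering: O1, C2, C3, C4, C4a, C5–C8, C8a) comes from its tris-MOM ether by acetal cleavage; no ring is touched after the key step.
- Ring C is cut at O1–C8a and C4–C4a. A fluoride-triggered annulation joins a ring-A aryne (C4a≡C8a, MOM-oxygens on C5 and C7, prenyl on C8) to the (S)-β-hydroxy ester O1–C2(ring B)–C3–C4(=O)OMe. Rings A and B are bought as benzenes; ring C is the only ring formed, and it is formed last.
- Enabling feature: in ring A the ether oxygen O1 and the acyl carbon C4 sit on the adjacent carbons C8a and C4a, the ortho pattern left when a nucleophile/electrophile pair adds across an aryne. The C5 oxygen flanks C4a, so an alkoxy group there polarises the aryne to take oxygen at C8a and carbanion character at C4a. C2 keeps its configuration because its C–O bond already exists.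
- Aryne precursor (ortho-silylaryl triflate): phloroglucinol → bis-MOM ether → N-isopropyl carbamate → two directed ortho-metalations (SiMe3, then prenyl) → carbamate-to-triflate exchange.
- β-Hydroxy ester: 4-bromophenol → MOM ether → γ-selective Suzuki–Miyaura reverse prenylation → ortho-lithiation/acetylation → Claisen condensation → asymmetric transfer hydrogenation, which sets C2 as (S).

Key step: step 11

Remark: C2 of the target is (S); since O > aryl > CH2 > H holds at this carbon in every intermediate, the descriptor is the same from the β-hydroxy ester onward.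

## Route

Step 1
Reactants: 1 phloroglucinol (benzene-1,3,5-triol)
Product: 2 3,5-bis(methoxymethoxy)phenol
Conditions: MOMCl (2.0 equiv), i-Pr2NEt (2.2 equiv), DMF, 0 °C to rt; chromatography
Reagents that add atoms: chloromethyl methyl ether, COCCl
Why: Williamson-type O-alkylation of the symmetric triol is statistical, so two equivalents of the chloromethyl ether should give the bis-ether as the main product, separable from the mono- and tris-ethers.

Step 2
Reactants: 2 3,5-bis(methoxymethoxy)phenol
Product: 3 3,5-bis(methoxymethoxy)phenyl N-(propan-2-yl)carbamate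
Conditions: i-PrNCO, Et3N (cat.), CH2Cl2, rt
Reagents that add atoms: isopropyl isocyanate, CC(C)N=C=O
Why: Base-catalysed addition of the phenol to the isocyanate (carbamoylation) puts the strongest ortho-directing group on the one oxygen that later becomes the triflate.

Step 3
Reactants: 3 3,5-bis(methoxymethoxy)phenyl N-(propan-2-yl)carbamate
Product: 7 3,5-bis(methoxymethoxy)-2-(trimethylsilyl)phenyl N-(propan-2-yl)carbamate, via N-trimethylsilyl carbamate 4 (not isolated), via aryllithium 5 (not isolated), via bis-silyl carbamate 6 (not isolated)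
Conditions: TMSOTf, TMEDA, Et2O, 0 °C to rt; n-BuLi, TMEDA, −78 °C; TMSCl, −78 °C to rt; aq. NH4Cl
Reagents that add atoms: chlorotrimethylsilane, C[Si](C)(C)Cl (C-silyl group of 7); trimethylsilyl trifluoromethanesulfonate, C[Si](C)(C)OS(=O)(=O)C(F)(F)F (N-silyl group of 4 to 6 only, lost on work-up); n-butyllithium, [Li]CCCC (lithium of 5 only)
Why: Directed ortho-metalation of the N-silylated carbamate should occur at C2 (equivalent to C6), where carbamate and OMOM cooperate, in preference to C4 between the two weaker OMOM directors, and the aryllithium is silylated by TMSCl before the labile N–SiMe3 bond is hydrolysed on work-up.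

Step 4
Reactants: 7 3,5-bis(methoxymethoxy)-2-(trimethylsilyl)phenyl N-(propan-2-yl)carbamate
Product: 12 3,5-bis(methoxymethoxy)-2-(3-methylbut-2-en-1-yl)-6-(trimethylsilyl)phenyl N-(propan-2-yl)carbamate, via N-tert-butyldimethylsilyl carbamate 8 (not isolated), via aryllithium 9 (not isolated), via arylcopper 10 (not isolated), via N-tert-butyldimethylsilyl prenyl carbamate 11 (not isolated)
Conditions: TBSOTf, TMEDA, Et2O, 0 °C to rt; n-BuLi, TMEDA, −78 °C; CuBr·SMe2, −78 to −40 °C; prenyl bromide, −40 °C to rt; aq. citric acid (10%), 0 °C to rt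
Reagents that add atoms: 1-bromo-3-methylbut-2-ene (prenyl bromide), CC(C)=CCBr; tert-butyldimethylsilyl trifluoromethanesulfonate, CC(C)(C)[Si](C)(C)OS(=O)(=O)C(F)(F)F (N-silyl group of 8 to 11 only, lost on work-up); n-butyllithium, [Li]CCCC (lithium of 9 only); CuBr·SMe2, [Cu]Br.CSC (copper of 10 only)
Why: The carbamate N–H is masked in the flask with the bulkier tert-butyldimethylsilyl group, whose N–Si bond should last through transmetalation and warming to room temperature in the presence of bromide (where a free carbamate anion would fragment to isocyanate and phenoxide), and a second directed ortho-metalation at the remaining position flanked by carbamate and OMOM, transmetalation to the arylcopper (which also suppresses anionic ortho-Fries migration) and SN2 allylation with prenyl bromide should give the linear prenyl group, because the hindered aryl disfavours attack at the disubstituted allyl terminus, before the mild citric acid work-up hydrolyses the N–Si bond without touching the MOM ethers.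

Step 5
Reactants: 12 3,5-bis(methoxymethoxy)-2-(3-methylbut-2-en-1-yl)-6-(trimethylsilyl)phenyl N-(propan-2-yl)carbamate
Product: 14 3,5-bis(methoxymethoxy)-2-(3-methylbut-2-en-1-yl)-6-(trimethylsilyl)phenyl trifluoromethanesulfonate, via phenol 13 (not isolated)
Conditions: DBU, Et2NH, MeCN, 40 °C; then PhNTf2, rt
Reagents that add atoms: N-phenylbis(trifluoromethanesulfonimide), O=S(=O)(N(c1ccccc1)S(=O)(=O)C(F)(F)F)C(F)(F)F
Why: E1cB cleavage of the N–H carbamate (the phenoxide leaves and diethylamine traps isopropyl isocyanate as a urea) followed by O-sulfonylation of the phenoxide in the same flask is the established conversion of ortho-silyl aryl carbamates into ortho-silylaryl triflates.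

Step 6
Reactants: 15 4-bromophenol
Product: 16 1-bromo-4-(methoxymethoxy)benzene
Conditions: MOMCl, i-Pr2NEt, CH2Cl2, 0 °C to rt
Reagents that add atoms: chloromethyl methyl ether, COCCl
Why: Williamson-type O-alkylation gives the MOM ether, which later directs ortho-lithiation and survives base, fluoride and organometallic steps.

Step 7
Reactants: 16 1-bromo-4-(methoxymethoxy)benzene
Product: 17 1-(methoxymethoxy)-4-(2-methylbut-3-en-2-yl)benzene
Conditions: prenylBpin (1.5 equiv), Pd(OAc)2 (2 mol %), di-tert-butyl(biaryl)phosphine ligand of the γ-selective protocol (confirmed by a short ligand screen), K3PO4 (aq.), MeCN, 70 °C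
Reagents that add atoms: 4,4,5,5-tetramethyl-2-(3-methylbut-2-en-1-yl)-1,3,2-dioxaborolane, CC(C)=CCB1OC(C)(C)C(C)(C)O1
Why: A Suzuki–Miyaura coupling of a γ,γ-disubstituted allylboronate run in its ligand-controlled γ-selective mode, where transmetalation with allylic transposition and fast reductive elimination join the aryl group to the tertiary allyl terminus, should give the 1,1-dimethylallyl (reverse prenyl) arene and not the linear isomer.

Step 8
Reactants: 17 1-(methoxymethoxy)-4-(2-methylbut-3-en-2-yl)benzene
Product: 19 1-[2-(methoxymethoxy)-5-(2-methylbut-3-en-2-yl)phenyl]ethan-1-one, via aryllithium 18 (not isolated)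
Conditions: n-BuLi, TMEDA, Et2O, 0 °C to rt; MeC(O)N(OMe)Me, −78 °C to rt; aq. NH4Cl
Reagents that add atoms: N-methoxy-N-methylacetamide, CC(=O)N(C)OC; n-butyllithium, [Li]CCCC (lithium of 18 only)
Why: Directed ortho-metalation by the OMOM group (both ortho positions are equivalent and the quaternary side chain has no acidic C–H) and Weinreb ketone synthesis with the acetamide, whose chelated tetrahedral intermediate prevents over-addition, should give the methyl ketone.

Step 9
Reactants: 19 1-[2-(methoxymethoxy)-5-(2-methylbut-3-en-2-yl)phenyl]ethan-1-one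
Product: 20 methyl 3-[2-(methoxymethoxy)-5-(2-methylbut-3-en-2-yl)phenyl]-3-oxopropanoate
Conditions: NaH (2.5 equiv), (MeO)2CO, THF, reflux; AcOH quench
Reagents that add atoms: dimethyl carbonate, COC(=O)OC
Why: A crossed Claisen condensation of the ketone enolate with dimethyl carbonate is driven to completion by deprotonation of the β-keto ester that forms.

Step 10
Reactants: 20 methyl 3-[2-(methoxymethoxy)-5-(2-methylbut-3-en-2-yl)phenyl]-3-oxopropanoate
Product: 21 methyl (3S)-3-hydroxy-3-[2-(methoxymethoxy)-5-(2-methylbut-3-en-2-yl)phenyl]propanoate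
Conditions: RuCl[(S,S)-TsDPEN](p-cymene) (1 mol %), HCO2H–Et3N (5:2), EtOAc, 40 °C
Reagents that add atoms: none
Why: In this Noyori–Ikariya asymmetric transfer hydrogenation the (S,S)-TsDPEN ruthenium hydride reduces aryl ketones with the aryl group held against the η6-arene, the sense that gives (S)-1-arylethanols and hence the (S)-carbinol that becomes C2, while the alkenes and the ester are left alone.

Step 11
Reactants: 14 3,5-bis(methoxymethoxy)-2-(3-methylbut-2-en-1-yl)-6-(trimethylsilyl)phenyl trifluoromethanesulfonate; 21 methyl (3S)-3-hydroxy-3-[2-(methoxymethoxy)-5-(2-methylbut-3-en-2-yl)phenyl]propanoate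
Product: 23 (2S)-5,7-bis(methoxymethoxy)-2-[2-(methoxymethoxy)-5-(2-methylbut-3-en-2-yl)phenyl]-8-(3-methylbut-2-en-1-yl)-2,3-dihydro-4H-chromen-4-one, via aryne 22 (not isolated)
Conditions: CsF (4 equiv), THF, 65 °C, slow addition of 14 (1.5 equiv)
Reagents that add atoms: none
Why: Proposed new method: fluoride removes the silyl group of 14 and triflate leaves to give aryne 22; the fluoride-activated secondary hydroxyl of 21 adds to the aryne carbon that becomes C8a, and the aryl anion formed at C4a, held within six-ring reach of the ester carbonyl, attacks it and expels methoxide, so that the O1–C8a and C4–C4a bonds and ring C arise in one operation. The closest known reaction type is the fluoride-mediated annulation of arynes with salicylate or anthranilate esters to xanthones and acridones, in which a heteroatom nucleophile adds and the aryl anion is acylated intramolecularly; an aliphatic secondary β-hydroxy ester has not been shown in that role, and the reasoning is that its O-adduct has the same six-membered reach to the ester. Ring C closes by a 6-exo-trig attack of the aryl anion on the ester carbonyl (addition–elimination). No stereocentre is formed: C2 is the carbinol carbon of 21, its C–O bond is never broken, and the (S) configuration set in step 10 is carried over. The step needs O-attack at C8a and not C4a, which the inductively withdrawing C5 methoxymethoxy group next to C4a should secure (as in 3-alkoxy- and 3,5-dialkoxybenzynes, where the nucleophile enters at the distal aryne carbon) against the modest steric bias of the C8 prenyl group. It also needs acylation to outrun protonation of the aryl anion, which the intramolecular ester and the aprotic THF medium should favour.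

Step 12
Reactants: 23 (2S)-5,7-bis(methoxymethoxy)-2-[2-(methoxymethoxy)-5-(2-methylbut-3-en-2-yl)phenyl]-8-(3-methylbut-2-en-1-yl)-2,3-dihydro-4H-chromen-4-one
Product: 24 (2S)-5,7-dihydroxy-2-[2-hydroxy-5-(2-methylbut-3-en-2-yl)phenyl]-8-(3-methylbut-2-en-1-yl)-2,3-dihydro-4H-chromen-4-one
Conditions: 3 M HCl (aq.)–MeOH, 40 °C
Reagents that add atoms: none
Why: Acid-catalysed acetal exchange with methanol should remove the three aryl MOM groups as dimethoxymethane under conditions mild enough to spare the prenyl and vinyl alkenes and, being base-free, to avoid retro-oxa-Michael opening at C2.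

## Compound list

1 | phloroglucinol (benzene-1,3,5-triol) | Oc1cc(O)cc(O)c1 | starting material
2 | 3,5-bis(methoxymethoxy)phenol | COCOc1cc(O)cc(OCOC)c1 | intermediate
3 | 3,5-bis(methoxymethoxy)phenyl N-(propan-2-yl)carbamate | COCOc1cc(OCOC)cc(OC(=O)NC(C)C)c1 | intermediate
4 | 3,5-bis(methoxymethoxy)phenyl N-(propan-2-yl)-N-(trimethylsilyl)carbamate | COCOc1cc(OCOC)cc(OC(=O)N(C(C)C)[Si](C)(C)C)c1 | intermediate (not isolated)
5 | 2-lithio derivative of 4 (lithium between carbamate and OMOM) | COCOc1cc(OCOC)c([Li])c(OC(=O)N(C(C)C)[Si](C)(C)C)c1 | intermediate (not isolated)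
6 | 3,5-bis(methoxymethoxy)-2-(trimethylsilyl)phenyl N-(propan-2-yl)-N-(trimethylsilyl)carbamate | COCOc1cc(OCOC)c([Si](C)(C)C)c(OC(=O)N(C(C)C)[Si](C)(C)C)c1 | intermediate (not isolated)
7 | 3,5-bis(methoxymethoxy)-2-(trimethylsilyl)phenyl N-(propan-2-yl)carbamate | COCOc1cc(OCOC)c([Si](C)(C)C)c(OC(=O)NC(C)C)c1 | intermediate
8 | 3,5-bis(methoxymethoxy)-2-(trimethylsilyl)phenyl N-[tert-butyl(dimethyl)silyl]-N-(propan-2-yl)carbamate | COCOc1cc(OCOC)c([Si](C)(C)C)c(OC(=O)N(C(C)C)[Si](C)(C)C(C)(C)C)c1 | intermediate (not isolated)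
9 | 6-lithio derivative of 8 (lithium between carbamate and OMOM) | COCOc1cc(OCOC)c([Si](C)(C)C)c(OC(=O)N(C(C)C)[Si](C)(C)C(C)(C)C)c1[Li] | intermediate (not isolated)
10 | 6-cuprio derivative of 8 (arylcopper) | COCOc1cc(OCOC)c([Si](C)(C)C)c(OC(=O)N(C(C)C)[Si](C)(C)C(C)(C)C)c1[Cu] | intermediate (not isolated)
11 | 3,5-bis(methoxymethoxy)-2-(3-methylbut-2-en-1-yl)-6-(trimethylsilyl)phenyl N-[tert-butyl(dimethyl)silyl]-N-(propan-2-yl)carbamate | COCOc1cc(OCOC)c([Si](C)(C)C)c(OC(=O)N(C(C)C)[Si](C)(C)C(C)(C)C)c1CC=C(C)C | intermediate (not isolated)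
12 | 3,5-bis(methoxymethoxy)-2-(3-methylbut-2-en-1-yl)-6-(trimethylsilyl)phenyl N-(propan-2-yl)carbamate | COCOc1cc(OCOC)c([Si](C)(C)C)c(OC(=O)NC(C)C)c1CC=C(C)C | intermediate
13 | 3,5-bis(methoxymethoxy)-2-(3-methylbut-2-en-1-yl)-6-(trimethylsilyl)phenol | COCOc1cc(OCOC)c([Si](C)(C)C)c(O)c1CC=C(C)C | intermediate (not isolated)
14 | 3,5-bis(methoxymethoxy)-2-(3-methylbut-2-en-1-yl)-6-(trimethylsilyl)phenyl trifluoromethanesulfonate | COCOc1cc(OCOC)c([Si](C)(C)C)c(OS(=O)(=O)C(F)(F)F)c1CC=C(C)C | intermediate
15 | 4-bromophenol | Oc1ccc(Br)cc1 | starting material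
16 | 1-bromo-4-(methoxymethoxy)benzene | COCOc1ccc(Br)cc1 | intermediate
17 | 1-(methoxymethoxy)-4-(2-methylbut-3-en-2-yl)benzene | COCOc1ccc(C(C)(C)C=C)cc1 | intermediate
18 | [2-(methoxymethoxy)-5-(2-methylbut-3-en-2-yl)phenyl]lithium | COCOc1ccc(C(C)(C)C=C)cc1[Li] | intermediate (not isolated)
19 | 1-[2-(methoxymethoxy)-5-(2-methylbut-3-en-2-yl)phenyl]ethan-1-one | COCOc1ccc(C(C)(C)C=C)cc1C(C)=O | intermediate
20 | methyl 3-[2-(methoxymethoxy)-5-(2-methylbut-3-en-2-yl)phenyl]-3-oxopropanoate | COCOc1ccc(C(C)(C)C=C)cc1C(=O)CC(=O)OC | intermediate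
21 | methyl (3S)-3-hydroxy-3-[2-(methoxymethoxy)-5-(2-methylbut-3-en-2-yl)phenyl]propanoate | COCOc1ccc(C(C)(C)C=C)cc1[C@@H](O)CC(=O)OC | intermediate
22 | 3,5-bis(methoxymethoxy)-6-(3-methylbut-2-en-1-yl)benzyne (aryne bond C1–C2) | CC(C)=CCC1=C(OCOC)C=C(OCOC)C#C1 | intermediate (not isolated)
23 | (2S)-5,7-bis(methoxymethoxy)-2-[2-(methoxymethoxy)-5-(2-methylbut-3-en-2-yl)phenyl]-8-(3-methylbut-2-en-1-yl)-2,3-dihydro-4H-chromen-4-one | C=CC(C)(C)c1ccc(OCOC)c([C@@H]2CC(=O)c3c(OCOC)cc(OCOC)c(CC=C(C)C)c3O2)c1 | intermediate
24 | (2S)-5,7-dihydroxy-2-[2-hydroxy-5-(2-methylbut-3-en-2-yl)phenyl]-8-(3-methylbut-2-en-1-yl)-2,3-dihydro-4H-chromen-4-one | C=CC(C)(C)c1ccc(O)c([C@@H]2CC(=O)c3c(O)cc(O)c(CC=C(C)C)c3O2)c1 | target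

## Step count and risks

Total step count: 12. Longest linear sequence: 7 steps (steps 1–5, 11, 12; the other branch, steps 6–10, 11, 12, is equally long).

Steps most likely to fail:

1. Step 11 (proposed new method). What may go wrong:
   - protonation of the C4a aryl anion before it reaches the ester, which would give plain O-arylation;
   - attack of the hydroxyl at the wrong aryne carbon, or sluggish attack next to the prenyl group;
   - consumption of the aryne by THF or by ene reaction with the alkenes;
   - fluoride-induced retro-oxa-Michael opening and reclosure of the product, which would erode the configuration at C2.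

   Fallback: it sets out from 20 (with 14 as partner), comes back at 23 and uses only known reaction types. Reduction of 20 with the enantiomeric catalyst RuCl[(R,R)-TsDPEN](p-cymene) under the conditions of step 10 should give methyl (3R)-3-hydroxy-3-[2-(methoxymethoxy)-5-(2-methylbut-3-en-2-yl)phenyl]propanoate F1. Silylation (TIPSOTf, 2,6-lutidine, CH2Cl2) should give methyl (3R)-3-[2-(methoxymethoxy)-5-(2-methylbut-3-en-2-yl)phenyl]-3-[(triisopropylsilyl)oxy]propanoate F2, a hindered silyl ether chosen to survive fluoride in THF. Saponification (LiOH, THF–H2O) should give (3R)-3-[2-(methoxymethoxy)-5-(2-methylbut-3-en-2-yl)phenyl]-3-[(triisopropylsilyl)oxy]propanoic acid F3. Heating F3 with 14 and CsF in THF at 125 °C (sealed tube) is the known addition of a carboxylate to an aryne with 1,3-acyl shift of the aryl ester anion to an ortho-hydroxyaryl ketone. It should give (3R)-1-[2-hydroxy-4,6-bis(methoxymethoxy)-3-(3-methylbut-2-en-1-yl)phenyl]-3-[2-(methoxymethoxy)-5-(2-methylbut-3-en-2-yl)phenyl]-3-[(triisopropylsilyl)oxy]propan-1-one F4, with oxygen at C8a and acyl at C4a as before. Desilylation (TBAF, AcOH, THF) should give (3R)-3-hydroxy-1-[2-hydroxy-4,6-bis(methoxymethoxy)-3-(3-methylbut-2-en-1-yl)phenyl]-3-[2-(methoxymethoxy)-5-(2-methylbut-3-en-2-yl)phenyl]propan-1-one F5. Mitsunobu cyclisation (PPh3, DIAD, THF, 0 °C), a known closure of such ketols to flavanones with inversion at the carbinol carbon, should then give 23 with the (2S) configuration.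

2. Step 4. What may go wrong:
   - metalation at the site between the two OMOM groups or at a silyl methyl group;
   - carbamoyl migration before transmetalation;
   - allylation with allylic transposition.

   Fallback: it sets out from 7 and comes back at 13, which is triflated to 14 as in the second half of step 5. Carbamate cleavage (DBU, Et2NH, MeCN, 40 °C) should give 3,5-bis(methoxymethoxy)-2-(trimethylsilyl)phenol F6. O-Alkylation with methyl 2-methylbut-3-en-2-yl carbonate and Pd(PPh3)4 (cat.) in THF at 0 °C should give the tertiary allyl ether 1-[(2-methylbut-3-en-2-yl)oxy]-3,5-bis(methoxymethoxy)-2-(trimethylsilyl)benzene F7. Aromatic Claisen rearrangement (toluene, 110 °C) to the only free ortho position should then deliver the prenyl phenol 13 with the linear prenyl group, without any organolithium step on a prenylated or silylated arene.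

3. Step 12. What may go wrong:
   - acid-induced cyclisation of the C8 prenyl alkene onto the freed C7 hydroxyl (chroman formation);
   - addition of HCl or methanol to the alkenes;
   - incomplete cleavage of the three acetals.

   Fallback: it sets out from 23 and comes back at 24 without Brønsted acid. TMSOTf with 2,2′-bipyridyl in MeCN at 0 °C to rt exchanges aryl MOM ethers for aryl silyl ethers and should give (2S)-2-[5-(2-methylbut-3-en-2-yl)-2-[(trimethylsilyl)oxy]phenyl]-8-(3-methylbut-2-en-1-yl)-5,7-bis[(trimethylsilyl)oxy]-2,3-dihydro-4H-chromen-4-one F8. Neutral hydrolysis (H2O–MeOH, rt) should then give 24.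

Further compounds
F1 | step 11 | methyl (3R)-3-hydroxy-3-[2-(methoxymethoxy)-5-(2-methylbut-3-en-2-yl)phenyl]propanoate | COCOc1ccc(C(C)(C)C=C)cc1[C@H](O)CC(=O)OC
F2 | step 11 | methyl (3R)-3-[2-(methoxymethoxy)-5-(2-methylbut-3-en-2-yl)phenyl]-3-[(triisopropylsilyl)oxy]propanoate | COCOc1ccc(C(C)(C)C=C)cc1[C@H](O[Si](C(C)C)(C(C)C)C(C)C)CC(=O)OC
F3 | step 11 | (3R)-3-[2-(methoxymethoxy)-5-(2-methylbut-3-en-2-yl)phenyl]-3-[(triisopropylsilyl)oxy]propanoic acid | COCOc1ccc(C(C)(C)C=C)cc1[C@H](O[Si](C(C)C)(C(C)C)C(C)C)CC(=O)O
F4 | step 11 | (3R)-1-[2-hydroxy-4,6-bis(methoxymethoxy)-3-(3-methylbut-2-en-1-yl)phenyl]-3-[2-(methoxymethoxy)-5-(2-methylbut-3-en-2-yl)phenyl]-3-[(triisopropylsilyl)oxy]propan-1-one | COCOc1ccc(C(C)(C)C=C)cc1[C@H](O[Si](C(C)C)(C(C)C)C(C)C)CC(=O)c1c(OCOC)cc(OCOC)c(CC=C(C)C)c1O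
F5 | step 11 | (3R)-3-hydroxy-1-[2-hydroxy-4,6-bis(methoxymethoxy)-3-(3-methylbut-2-en-1-yl)phenyl]-3-[2-(methoxymethoxy)-5-(2-methylbut-3-en-2-yl)phenyl]propan-1-one | COCOc1ccc(C(C)(C)C=C)cc1[C@H](O)CC(=O)c1c(OCOC)cc(OCOC)c(CC=C(C)C)c1O
F6 | step 4 | 3,5-bis(methoxymethoxy)-2-(trimethylsilyl)phenol | COCOc1cc(OCOC)c([Si](C)(C)C)c(O)c1
F7 | step 4 | 1-[(2-methylbut-3-en-2-yl)oxy]-3,5-bis(methoxymethoxy)-2-(trimethylsilyl)benzene | COCOc1cc(OCOC)c([Si](C)(C)C)c(OC(C)(C)C=C)c1
F8 | step 12 | (2S)-2-[5-(2-methylbut-3-en-2-yl)-2-[(trimethylsilyl)oxy]phenyl]-8-(3-methylbut-2-en-1-yl)-5,7-bis[(trimethylsilyl)oxy]-2,3-dihydro-4H-chromen-4-one | C=CC(C)(C)c1ccc(O[Si](C)(C)C)c([C@@H]2CC(=O)c3c(O[Si](C)(C)C)cc(O[Si](C)(C)C)c(CC=C(C)C)c3O2)c1
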